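Both flasks are read at 6.0 h, but their loadings of E differ, and in summer the portions go in late. The text follows a dispute between Ana and Ben about what those hours give.

the same everywhere: Z 0.074 M

|  | G | E | temperature | remark | time |
|---|---|---|---|---|---|
| Thursday's | 2.5 equiv | 0.042 mol% (in portions, 3) | −10 °C | run made earlier; portions every 40 min |  |
| Friday's | 2.5 equiv | 0.081 mol% (in portions, 3) | 5 °C | run made earlier; portions every 40 min |  |
| noon | 2.50 equiv | 0.06 mol% | 5 °C | everything together at the start | 6.0 h |
| summer | 2.50 equiv | 0.1 mol% (in portions, 3) | 5 °C | the portions of E follow each other after 40 min, the first at the start | 6.0 h |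

| run | time / h | L / % |
|---|---|---|
| Thursday's | 0.417 | 0 |
| Thursday's | 1.33 | 3 |
| Thursday's | 2.00 | 5 |
| Thursday's | 3.00 | 11 |
| Thursday's | 5.00 | 22 |
| Thursday's | 6.00 | 26 |
| Friday's | 0.250 | 0 |
| Friday's | 0.417 | 7 |
| Friday's | 0.667 | 9 |
| Friday's | 1.00 | 14 |
| Friday's | 2.00 | 42 |
| Friday's | 3.00 | 61 |

(each reading ± 1.5 percentage points)

1. which one finishes higher in amount of L, in percent of the Z charged ("neither" within 2 percentage points) (noon / summer / neither)
2. amount of L at the end, in percent of the Z charged, noon
3. amount of L at the end, in percent of the Z charged, summer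



Friday's run has the [Z], the G and the temperature of both flasks, so both chemists read it and convert. Noon stands at 4.44 h and summer at 6.58 h of Friday hours, the exposure to E: the time of reading less the mean delay of the portions, multiplied by the loading of E over Friday's. Portions at the start and after one and two intervals are on average one interval late. Summer therefore has more exposure than noon.

Ben holds that L grows in proportion to exposure, zero order in Z. Between its readings at 3.00 h and 6.00 h, Thursday's L grew by a factor of 2.36, while the time less the delay grew by 2.29. Friday's 42% at 1.33 h of exposure then puts the whole charge of Z, the limiting reagent against 2.50 equiv of G, at 3.17 h. On his line both flasks pass that mark, so Ben says neither.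

Ana answers that at 2.33 h Ben's line gives 73.5%, while Friday's reading is 61%, far beyond the scatter of 1.5 percentage points. She reads first order in Z, with a constant of 0.404 h⁻¹ on the Friday clock, taken from that one reading. That gives 83.4% for noon and 93.0% for summer.

The forecast, on her side, stands lower: summer ahead, noon 78%, summer 90%. Its words are “Enzyme decay over 6 h is not well defined, so I shade the estimates down”.

The simulation gives summer ahead, with noon at 79.3% and summer at 84.7%. Ben's neither falls, and the forecast's summer is 5.3 points too high.

    E → D (k = 0.00230 h⁻¹, Ea = 211 kJ mol⁻¹)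
    G + Q ⇌ J (K = 3.60 M⁻¹, k = 1.20 × 10⁵ M⁻¹ h⁻¹, Ea = 49.0 kJ mol⁻¹, ΔH = −2.00 kJ mol⁻¹)
    Z + E ⇌ Q (K = 15.0 M⁻¹, k = 52000 M⁻¹ h⁻¹, Ea = 38.0 kJ mol⁻¹, ΔH = −26.0 kJ mol⁻¹)
    J → E + L (k = 2300 h⁻¹, Ea = 67.0 kJ mol⁻¹)
    2 Z → X (k = 0.770 M⁻¹ h⁻¹, Ea = 59.0 kJ mol⁻¹)
    (constants at 5 °C)

Of the Z charged, summer at 6.0 h holds 1.86% free, 84.7% as L and 13.4% as X. The step in which two Z give X is the main reason that L in summer stays short of the Z charged: without it, summer ends at 96.9% rather than 84.7%. Ben's line fits noon at low exposure. For noon at 3.00 h it gives 70.0% against 59.2% in the flask, but for noon stopped at 1.5 h, with 1.11 h of exposure, it gives 35.0% against 36.4%.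

Readings and results are calculated for an exercise; the scatter is artificial.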